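**Strategy.** The lower pyran ring (ring F: O1–C2–C3–C4–C4a–C8a) is disconnected at C4–C4a. Epicatechin is first joined through C4 to symmetric phloroglucinol. In the resulting D-ring the oxygen para to the interflavan carbon (future O1, para to C6) is flanked by two equivalent C–H carbons (future C4a and C8). This oxygen is etherified with inversion by an enantiopure anti-1-aryl-2,3-epoxypropanol that already carries the galloylated E-ring. The key step, a 6-endo Friedel–Crafts epoxide–arene alkylation, lets either equivalent carbon attack the terminal epoxide carbon. It closes ring F, fixes the 4→6 constitution by symmetry, carries the cis-2R,3R centres through untouched and frees 3-OH for the second gallate.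

Key step: step 9

Remark (labels and one assumption): upper unit = epicatechin (rings A, C, B); lower unit = rings D (phloroglucinol), F (pyran), E (pyrogallol), its atoms marked (L); Bn = benzyl; Ar(E) = 7-[3,4,5-tris(benzyloxy)benzoyloxy]-2,2-diphenyl-1,3-benzodioxol-5-yl. It is assumed that the diphenylmethylene ketal is cleaved in the same hydrogenolysis as the benzyl ethers.

**Step 1**
Reactants: 1 (−)-epicatechin; 2 benzyl bromide
Product: 4 3,5,7,3′,4′-penta-O-benzyl-(−)-epicatechin, via 5,7,3′,4′-tetra-O-benzylepicatechin 3 (not isolated)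
Conditions: NaH (4.4 equiv), BnBr (4.4 equiv), DMF, −78 °C → rt; then NaH (1.5 equiv), BnBr (1.5 equiv), Bu4NI (cat.), 0 °C → rt
Reagents that add atoms: benzyl bromide, BrCc1ccccc1
Why: Williamson etherification in which the four phenoxides are alkylated first at low temperature and the hindered secondary 3-alkoxide afterwards, with no stereocentre touched.

**Step 2**
Reactants: 4 penta-O-benzylepicatechin; 5 2-ethoxyethanol
Product: 6 4β-(2-ethoxyethoxy)-3,5,7,3′,4′-penta-O-benzylepicatechin (3,4-trans)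
Conditions: DDQ (2 equiv), 2-ethoxyethanol (5 equiv), CH2Cl2, rt
Reagents that add atoms: 2-ethoxyethanol, CCOCCO
Why: DDQ benzylic oxidation at C4 of the electron-rich A-ring gives the C4 cation, which the alcohol should trap anti to the 3-benzyloxy group (4β); this centre is ionised again in step 3, so its purity is immaterial.

**Step 3**
Reactants: 6 4β-(2-ethoxyethoxy) ether; 7 phloroglucinol
Product: 8 4β-(2,4,6-trihydroxyphenyl)-3,5,7,3′,4′-penta-O-benzylepicatechin (2,3-cis-3,4-trans; D-ring triol)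
Conditions: phloroglucinol (6 equiv), BF3·OEt2 (0.3 equiv), THF–CH2Cl2, −30 → 0 °C
Reagents that add atoms: phloroglucinol, Oc1cc(O)cc(O)c1
Why: Lewis-acid-mediated Friedel–Crafts arylation of the C4 cation by symmetric phloroglucinol (one constitution only, excess nucleophile suppressing double alkylation), attack anti to the axial 3-benzyloxy group setting the 4β (3,4-trans) interflavan stereocentre by substrate control.

**Step 4**
Reactants: 9 3,4,5-trihydroxybenzaldehyde; 10 dichlorodiphenylmethane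
Product: 11 7-hydroxy-2,2-diphenyl-1,3-benzodioxole-5-carbaldehyde
Conditions: Ph2CCl2 (1.1 equiv), Ph2O, 175 °C
Reagents that add atoms: dichlorodiphenylmethane, ClC(Cl)(c1ccccc1)c1ccccc1
Why: Diphenylmethylene ketalisation of a vicinal diol pair of the symmetric pyrogallol (either pair gives the same compound) leaves exactly one meta-hydroxyl free.

**Step 5**
Reactants: 11 hydroxy-aldehyde; 12 3,4,5-tris(benzyloxy)benzoic acid
Product: 13 6-formyl-2,2-diphenyl-1,3-benzodioxol-4-yl 3,4,5-tris(benzyloxy)benzoate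
Conditions: DCC (1.2 equiv), DMAP (cat.), CH2Cl2, 0 °C → rt
Reagents that add atoms: 3,4,5-tris(benzyloxy)benzoic acid, OC(=O)c1cc(OCc2ccccc2)c(OCc2ccccc2)c(OCc2ccccc2)c1
Why: Steglich esterification of the single free phenol installs the E-ring gallate (the future 3′-O-galloyl of the lower unit) before any sensitive functionality exists.

**Step 6**
Reactants: 13 ester-aldehyde; 14 vinylmagnesium bromide
Product: 15 rac-6-(1-hydroxyprop-2-en-1-yl)-2,2-diphenyl-1,3-benzodioxol-4-yl 3,4,5-tris(benzyloxy)benzoate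
Conditions: CH2=CHMgBr (1.1 equiv, slow addition), THF, −78 °C; aq. NH4Cl
Reagents that add atoms: vinylmagnesium bromide, C=C[Mg]Br
Why: Grignard 1,2-addition, the aldehyde being far more electrophilic at −78 °C than the electron-rich aryl benzoate; the carbinol is racemic and is resolved in step 7.

**Step 7**
Reactants: 15 racemic allylic alcohol; 16 tert-butyl hydroperoxide
Product: 17 6-{(S)-hydroxy[(2R)-oxiran-2-yl]methyl}-2,2-diphenyl-1,3-benzodioxol-4-yl 3,4,5-tris(benzyloxy)benzoate (anti/erythro epoxy alcohol)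
Conditions: Ti(OiPr)4 (10 mol %), L-(+)-DIPT (15 mol %), TBHP (0.6 equiv), 4 Å MS, CH2Cl2, −20 °C
Reagents that add atoms: tert-butyl hydroperoxide, CC(C)(C)OO
Why: Sharpless kinetic resolution in which the L-(+)-tartrate catalyst should epoxidise the (R)-carbinol fast, on the face that gives the (2R)-oxirane anti to the hydroxyl (reagent control of both centres), while the (S)-alcohol is left behind.

**Step 8**
Reactants: 8 D-ring triol; 17 epoxy alcohol; 18 benzyl alcohol
Product: 20 4β-{2,6-bis(benzyloxy)-4-[(R)-Ar(E)((2R)-oxiran-2-yl)methoxy]phenyl}-3,5,7,3′,4′-penta-O-benzylepicatechin, via para-O-alkylated D-ring diol 19 (not isolated)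
Conditions: 17 (1.05 equiv), PPh3, DIAD (1.2 equiv each), toluene–THF, 0 °C → rt; then BnOH, PPh3, DIAD (3 equiv each), rt
Reagents that add atoms: benzyl alcohol, OCc1ccccc1
Why: Two Mitsunobu etherifications in one pot, in which the least hindered hydroxyl (para to the interflavan carbon) should be alkylated first by the secondary benzylic carbinol with SN2 inversion (1S to 1R, the threo ether that maps onto the 2,3-cis flavan), the adjacent epoxide and the acyloxy E-ring disfavouring ionisation, after which benzyl alcohol caps the two flanked hydroxyls under neutral conditions that spare epoxide and aryl ester.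

**Step 9**
Reactants: 20 epoxy aryl ether
Product: 21 (2R,3R)-5,7-bis(benzyloxy)-2-Ar(E)-6-(3,5,7,3′,4′-penta-O-benzylepicatechin-4β-yl)chroman-3-ol (protected epicatechin-(4β→6)-epigallocatechin 3′-O-gallate with free 3-OH)
Conditions: AuCl3 (5 mol %), AgOTf (15 mol %), 4 Å MS, (CH2Cl)2 (0.01 M), 0 °C → rt
Reagents that add atoms: none
Why: The Lewis acid activates the terminal epoxide, and the D-ring carbon ortho to the ether oxygen (also ortho and para to the two benzyloxy groups) opens it at the primary carbon C4(L) in an SN2-like Friedel–Crafts alkylation, after which rearomatisation passes the proton to the alkoxide and leaves the C3(L) hydroxyl. The closest known reaction type is the intramolecular Friedel–Crafts epoxide–arene cyclisation of aryl 2,3-epoxypropyl ethers to chroman-3-ols, known under gold/silver catalysis for 1-aryl-2,3-epoxypropyl aryl ethers that give flavan-3-ols. Ring F closes in the 6-endo-tet mode through the C4(L)–C4a(L) bond, the 5-exo alternative requiring attack on the hindered internal carbon next to the benzylic ether centre. No stereocentre is formed: C2(L) (set by the Mitsunobu inversion) and C3(L) (set by the Sharpless epoxidation) keep their C–O bonds, so the 2R,3R cis pair is transferred intact. No regioselectivity between the two arene positions ortho to O1(L) is required, because they are equivalent by the local twofold symmetry of the 4-alkoxy-2,6-dibenzyloxyphenyl ring and either closure places the upper unit at C6(L), never at C8(L). Chemoselectivity against ionisation of the benzylic C2(L)–O1(L) bond rests on the mild catalyst and on the acyloxy-deactivated E-ring next to the epoxide.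

**Step 10**
Reactants: 21 flavan-3-ol; 12 3,4,5-tris(benzyloxy)benzoic acid
Product: 22 3-O-[3,4,5-tris(benzyloxy)benzoate] of 21 (fully protected epicatechin-(4β→6)-epigallocatechin 3,3′-di-O-gallate)
Conditions: 12 (1.5 equiv), DCC, DMAP, CH2Cl2, rt
Reagents that add atoms: 3,4,5-tris(benzyloxy)benzoic acid, OC(=O)c1cc(OCc2ccccc2)c(OCc2ccccc2)c(OCc2ccccc2)c1
Why: Steglich esterification of the axial C3(L) hydroxyl, the only free hydroxyl in the molecule, with retention at C3(L).

**Step 11**
Reactants: 22 fully protected dimer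
Product: 23 epicatechin-(4β→6)-epigallocatechin 3,3′-di-O-gallate (target, CNP0237700.1)
Conditions: H2 (1 atm), Pd(OH)2/C, THF–MeOH, rt
Reagents that add atoms: none
Why: Catalytic hydrogenolysis should remove the thirteen benzyl ethers and the diphenylmethylene ketal in one operation under neutral conditions that leave both gallate esters, the interflavan bond and all stereocentres untouched and avoid base-induced galloyl migration on the E-ring.

**Compound list**

1 | (−)-epicatechin, (2R,3R) | C1c2c(O)cc(O)cc2O[C@H](c2ccc(O)c(O)c2)[C@@H]1O | starting material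
2 | benzyl bromide | BrCc1ccccc1 | starting material
3 | 5,7,3′,4′-tetra-O-benzyl-(−)-epicatechin | C1c2c(OCc3ccccc3)cc(OCc3ccccc3)cc2O[C@H](c2ccc(OCc3ccccc3)c(OCc3ccccc3)c2)[C@@H]1O | intermediate (not isolated)
4 | 3,5,7,3′,4′-penta-O-benzyl-(−)-epicatechin | C1c2c(OCc3ccccc3)cc(OCc3ccccc3)cc2O[C@H](c2ccc(OCc3ccccc3)c(OCc3ccccc3)c2)[C@@H]1OCc1ccccc1 | intermediate
5 | 2-ethoxyethanol | CCOCCO | starting material
6 | 4β-(2-ethoxyethoxy)-3,5,7,3′,4′-penta-O-benzylepicatechin (3,4-trans) | CCOCCO[C@H]1c2c(OCc3ccccc3)cc(OCc3ccccc3)cc2O[C@H](c2ccc(OCc3ccccc3)c(OCc3ccccc3)c2)[C@@H]1OCc1ccccc1 | intermediate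
7 | phloroglucinol | Oc1cc(O)cc(O)c1 | starting material
8 | 4β-(2,4,6-trihydroxyphenyl)-3,5,7,3′,4′-penta-O-benzylepicatechin (2,3-cis-3,4-trans) | Oc1cc(O)c([C@H]2c3c(OCc4ccccc4)cc(OCc4ccccc4)cc3O[C@H](c3ccc(OCc4ccccc4)c(OCc4ccccc4)c3)[C@@H]2OCc2ccccc2)c(O)c1 | intermediate
9 | 3,4,5-trihydroxybenzaldehyde | O=Cc1cc(O)c(O)c(O)c1 | starting material
10 | dichlorodiphenylmethane | ClC(Cl)(c1ccccc1)c1ccccc1 | starting material
11 | 7-hydroxy-2,2-diphenyl-1,3-benzodioxole-5-carbaldehyde | O=Cc1cc(O)c2OC(c3ccccc3)(c3ccccc3)Oc2c1 | intermediate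
12 | 3,4,5-tris(benzyloxy)benzoic acid | OC(=O)c1cc(OCc2ccccc2)c(OCc2ccccc2)c(OCc2ccccc2)c1 | starting material
13 | 6-formyl-2,2-diphenyl-1,3-benzodioxol-4-yl 3,4,5-tris(benzyloxy)benzoate | O=Cc1cc(OC(=O)c2cc(OCc3ccccc3)c(OCc3ccccc3)c(OCc3ccccc3)c2)c2OC(c3ccccc3)(c3ccccc3)Oc2c1 | intermediate
14 | vinylmagnesium bromide | C=C[Mg]Br | starting material
15 | rac-6-(1-hydroxyprop-2-en-1-yl)-2,2-diphenyl-1,3-benzodioxol-4-yl 3,4,5-tris(benzyloxy)benzoate | C=CC(O)c1cc(OC(=O)c2cc(OCc3ccccc3)c(OCc3ccccc3)c(OCc3ccccc3)c2)c2OC(c3ccccc3)(c3ccccc3)Oc2c1 | intermediate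
16 | tert-butyl hydroperoxide | CC(C)(C)OO | starting material
17 | 6-{(S)-hydroxy[(2R)-oxiran-2-yl]methyl}-2,2-diphenyl-1,3-benzodioxol-4-yl 3,4,5-tris(benzyloxy)benzoate (anti) | O[C@@H](c1cc(OC(=O)c2cc(OCc3ccccc3)c(OCc3ccccc3)c(OCc3ccccc3)c2)c2OC(c3ccccc3)(c3ccccc3)Oc2c1)[C@H]1CO1 | intermediate
18 | benzyl alcohol | OCc1ccccc1 | starting material
19 | 4β-{2,6-dihydroxy-4-[(R)-Ar(E)((2R)-oxiran-2-yl)methoxy]phenyl}-3,5,7,3′,4′-penta-O-benzylepicatechin | Oc1cc(O[C@H](c2cc(OC(=O)c3cc(OCc4ccccc4)c(OCc4ccccc4)c(OCc4ccccc4)c3)c3OC(c4ccccc4)(c4ccccc4)Oc3c2)[C@H]2CO2)cc(O)c1[C@H]1c2c(OCc3ccccc3)cc(OCc3ccccc3)cc2O[C@H](c2ccc(OCc3ccccc3)c(OCc3ccccc3)c2)[C@@H]1OCc1ccccc1 | intermediate (not isolated)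
20 | 4β-{2,6-bis(benzyloxy)-4-[(R)-Ar(E)((2R)-oxiran-2-yl)methoxy]phenyl}-3,5,7,3′,4′-penta-O-benzylepicatechin | c1ccccc1COc1cc(O[C@H](c2cc(OC(=O)c3cc(OCc4ccccc4)c(OCc4ccccc4)c(OCc4ccccc4)c3)c3OC(c4ccccc4)(c4ccccc4)Oc3c2)[C@H]2CO2)cc(OCc2ccccc2)c1[C@H]1c2c(OCc3ccccc3)cc(OCc3ccccc3)cc2O[C@H](c2ccc(OCc3ccccc3)c(OCc3ccccc3)c2)[C@@H]1OCc1ccccc1 | intermediate
21 | (2R,3R)-5,7-bis(benzyloxy)-2-Ar(E)-6-(3,5,7,3′,4′-penta-O-benzylepicatechin-4β-yl)chroman-3-ol | O=C(Oc1cc([C@H]2Oc3cc(OCc4ccccc4)c([C@H]4c5c(OCc6ccccc6)cc(OCc6ccccc6)cc5O[C@H](c5ccc(OCc6ccccc6)c(OCc6ccccc6)c5)[C@@H]4OCc4ccccc4)c(OCc4ccccc4)c3C[C@H]2O)cc2OC(c3ccccc3)(c3ccccc3)Oc12)c1cc(OCc2ccccc2)c(OCc2ccccc2)c(OCc2ccccc2)c1 | intermediate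
22 | 3-O-[3,4,5-tris(benzyloxy)benzoyl] derivative of 21 (fully protected dimer) | O=C(Oc1cc([C@H]2Oc3cc(OCc4ccccc4)c([C@H]4c5c(OCc6ccccc6)cc(OCc6ccccc6)cc5O[C@H](c5ccc(OCc6ccccc6)c(OCc6ccccc6)c5)[C@@H]4OCc4ccccc4)c(OCc4ccccc4)c3C[C@H]2OC(=O)c2cc(OCc3ccccc3)c(OCc3ccccc3)c(OCc3ccccc3)c2)cc2OC(c3ccccc3)(c3ccccc3)Oc12)c1cc(OCc2ccccc2)c(OCc2ccccc2)c(OCc2ccccc2)c1 | intermediate
23 | epicatechin-(4β→6)-epigallocatechin 3,3′-di-O-gallate (lower-unit 3-O and E-ring 3-O galloyl) | O=C(Oc1cc([C@H]2Oc3cc(O)c([C@H]4c5c(O)cc(O)cc5O[C@H](c5ccc(O)c(O)c5)[C@@H]4O)c(O)c3C[C@H]2OC(=O)c2cc(O)c(O)c(O)c2)cc(O)c1O)c1cc(O)c(O)c(O)c1 | target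

**Totals.** 11 steps in all. The longest linear sequence is 8 steps (steps 4–11, from 3,4,5-trihydroxybenzaldehyde); the epicatechin branch (steps 1–3) joins at step 8.

**Steps most likely to fail**

Step 9 (key step). Ionisation of the doubly activated benzylic C2(L)–O1(L) ether, or acid scrambling at the interflavan bond, may outrun the 6-endo alkylation under metal Lewis acid catalysis. The fallback moves the closure to the free-phenol stage and sets out from 19, isolated by stopping step 8 after its first stage. Warming 19 in hexafluoroisopropanol without any metal Lewis acid should suffice, because the free resorcinol-type D-ring is far more nucleophilic and the epoxide is activated by hydrogen bonding only. This should give the cyclised (2R,3R)-5,7-dihydroxy-2-Ar(E)-6-(penta-O-benzylepicatechin-4β-yl)chroman-3-ol F1. Selective phenol benzylation (BnBr, K2CO3, acetone) would return to the route at 21.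

Step 8. The first Mitsunobu stage may discriminate poorly between the para-hydroxyl and the two ortho-hydroxyls of triol 8. The fallback sets out from 8 and separates the differentiation from the fragment union. Silylation with the very bulky TIPSCl/imidazole should give the para-O-triisopropylsilyl diol F2, whose regioisomers can be separated and recycled. Benzylation (BnBr, K2CO3, DMF) would give the 2,6-di-O-benzyl silyl ether F3. Buffered TBAF would release 4β-[2,6-bis(benzyloxy)-4-hydroxyphenyl]-penta-O-benzylepicatechin F4, a single free phenol. Its Mitsunobu etherification with 17 returns to the route at 20.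

Step 7. Slow epoxidation of the monosubstituted alkene may leave too little rate difference between the enantiomers, and prolonged exposure may let titanium alkoxides open the benzylic epoxy alcohol. The fallback sets out from 13 and fixes the carbinol configuration by asymmetric C–C bond formation instead of resolution. Catalytic enantioselective addition of a vinylzinc reagent (chiral amino-alcohol ligand, antipode chosen for the R carbinol) should give (R)-6-(1-hydroxyprop-2-en-1-yl)-2,2-diphenyl-1,3-benzodioxol-4-yl 3,4,5-tris(benzyloxy)benzoate F5. A matched titanium–tartrate epoxidation (now fast and run to completion), or a vanadium-catalysed hydroxyl-directed epoxidation, would return to the route at 17.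

**Further compounds**

F1 | step 9 | (2R,3R)-5,7-dihydroxy-2-Ar(E)-6-(3,5,7,3′,4′-penta-O-benzylepicatechin-4β-yl)chroman-3-ol | O=C(Oc1cc([C@H]2Oc3cc(O)c([C@H]4c5c(OCc6ccccc6)cc(OCc6ccccc6)cc5O[C@H](c5ccc(OCc6ccccc6)c(OCc6ccccc6)c5)[C@@H]4OCc4ccccc4)c(O)c3C[C@H]2O)cc2OC(c3ccccc3)(c3ccccc3)Oc12)c1cc(OCc2ccccc2)c(OCc2ccccc2)c(OCc2ccccc2)c1
F2 | step 8 | 4β-[2,6-dihydroxy-4-(triisopropylsilyloxy)phenyl]-3,5,7,3′,4′-penta-O-benzylepicatechin | CC(C)[Si](C(C)C)(C(C)C)Oc1cc(O)c([C@H]2c3c(OCc4ccccc4)cc(OCc4ccccc4)cc3O[C@H](c3ccc(OCc4ccccc4)c(OCc4ccccc4)c3)[C@@H]2OCc2ccccc2)c(O)c1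
F3 | step 8 | 4β-[2,6-bis(benzyloxy)-4-(triisopropylsilyloxy)phenyl]-3,5,7,3′,4′-penta-O-benzylepicatechin | CC(C)[Si](C(C)C)(C(C)C)Oc1cc(OCc2ccccc2)c([C@H]2c3c(OCc4ccccc4)cc(OCc4ccccc4)cc3O[C@H](c3ccc(OCc4ccccc4)c(OCc4ccccc4)c3)[C@@H]2OCc2ccccc2)c(OCc2ccccc2)c1
F4 | step 8 | 4β-[2,6-bis(benzyloxy)-4-hydroxyphenyl]-3,5,7,3′,4′-penta-O-benzylepicatechin | Oc1cc(OCc2ccccc2)c([C@H]2c3c(OCc4ccccc4)cc(OCc4ccccc4)cc3O[C@H](c3ccc(OCc4ccccc4)c(OCc4ccccc4)c3)[C@@H]2OCc2ccccc2)c(OCc2ccccc2)c1
F5 | step 7 | (R)-6-(1-hydroxyprop-2-en-1-yl)-2,2-diphenyl-1,3-benzodioxol-4-yl 3,4,5-tris(benzyloxy)benzoate | C=C[C@@H](O)c1cc(OC(=O)c2cc(OCc3ccccc3)c(OCc3ccccc3)c(OCc3ccccc3)c2)c2OC(c3ccccc3)(c3ccccc3)Oc2c1
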